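| flask | substrate | first nucleophile | second nucleophile | remark | time |
|---|---|---|---|---|---|
| dusk | 0.0060 M | 0.050 M | 0.034 M | run made earlier |  |
| green | 0.0060 M | 0.0500 M | 0.0500 M |  | 3.0 h |
| amber | 0.015 M | 0.0500 M | 0.0500 M |  | 3.0 h |
| blue | 0.050 M | 0.0500 M | 0.0500 M |  | 3.0 h |
| teal | 0.15 M | 0.0500 M | 0.0500 M |  | 3.0 h |
| violet | 0.50 M | 0.0500 M | 0.0500 M |  | 3.0 h |

- dusk (time / min: target / %, other capture product / %, side product / %): 10.0: 1.5, 45.0, 0.2; 20.0: 0.3, 70.1, 0.1; 25.0: 0, 77.1, 0.1; 40.0: 0.8, 91.2, 0.2; 50.0: 0.6, 94.6, 0.6; 60.0: 0.1, 96.9, 0.5

(scatter of a reading: 0.5 percentage points)

- in percentages every species weighs as the substrate in it: one side product counts as two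
- "hardly changes" means that all values lie within two and a half points (for a concentration: within two and a half percent of the largest)

* share of target in all that became target or other capture product or side product for green, amber, blue, teal, violet, in this order
* the course of these numbers from the first flask to the last (hardly changes / rises all the way / falls, then rises / falls all the way / rises, then falls)

1. A small charge of substrate, 0.0060 M in the dusk run, met 0.034 M of second nucleophile. By 60.0 min, nearly all of the product read was other capture product.

2. In dusk, other capture product reads 91.2% at 40.0 min. The shortfall gives a first-order rate of 0.0608 min⁻¹, as a reading. Over 3.0 h that rate means 4.76 powers of ten of decay, so the substrate should not outlast the asked time.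

3. Teal's second nucleophile charge over its substrate charge is 33.3%. This ratio is the capture ceiling: the share of the substrate that the second nucleophile can take, one to one. For violet it is 10.0%.

4. One way to a row that hardly changes is that the second nucleophile outlasts the substrate in each flask. Green stands 0.921 powers of ten above balance, and blue's ceiling is 100%. Violet stands 1.00 powers of ten below balance. So the second nucleophile is the limiting reagent in teal and in violet, and that way to a flat row is closed.

5. The reckoning here puts green, amber and blue near zero. Substrate above the ceiling has to stop short of other capture product, and the first nucleophile can then take part of it. The first nucleophile charge is 33.3% of teal's substrate but 10.0% of violet's, so target has less room in violet. The row should rise at teal and fall at violet.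

6. The forecast gave 0.4%, 0.4%, 1.1%, 8.5%, 3.5%, with the course rises, then falls. At blue it said: “the second nucleophile just runs out”.

7. The flasks give 0%, 0%, 0.146%, 36.7%, 15.0%, with the course rises, then falls. The course agrees with the forecast; teal parts from it, at 36.7% against 8.5%.

    substrate → intermediate (k = 0.0616 min⁻¹)
    first nucleophile + intermediate ⇌ target (K = 51.4 M⁻¹, k = 145 M⁻¹ min⁻¹)
    second nucleophile + intermediate → other capture product (k = 263 M⁻¹ min⁻¹)
    substrate + intermediate → side product (k = 0.181 M⁻¹ min⁻¹)

In green at 0.188 h, the ratio of intermediate used by the second nucleophile to that used by the first, forward step alone, is 1.7. Yet green ends with target at 0% and other capture product at >99.9%, and the target step runs both ways. In teal, the second nucleophile stands at 0% of its charge, and other capture product stands at 33.3% against a ceiling of 33.3%. In violet, the second nucleophile also stands at 0% of its charge, and other capture product stands at 10.0% against a ceiling of 10.0%.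

All runs are calculated from invented constants; noise was put on by code.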